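**Plan**

1. Locants used below: C1 = C(=CH2); C2 = CH(OAc); C3–C7 = chain, C5 carrying Me; C8=C9(Me) = ring alkene; C10 = ring-fusion CH; C11 = cyclopentane CH bonded to C1; C12, C13 = cyclopentane CH2; C14 = C(Me); C15, C16 = carbinol carbons (C16 allylic). Ring B = cyclohexene C8–C9–C10–C14–C15–C16.
2. Retrosynthetic cuts: C1–C2 (Nozaki–Hiyama–Kishi macrocyclisation), then C7–C8 (B-alkyl Suzuki–Miyaura union of the core with the C2–C7 chain from (S)-β-citronellene), then C13–C14 of the cyclopentane. That last cut leads to a vinylcyclopropane lactone, and from there (C10–C11, C11–C14) to the vinyldiazoacetate of 3-methylcyclohexenol.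
3. Forward order: ring B is there from the start. Intramolecular cyclopropanation builds cyclopropane C10–C11–C14 and a temporary γ-lactone (C1–O–C9). The three-membered ring is then enlarged by the two vinyl carbons C12 and C13 to the cyclopentane. Ring B is reshaped (C9 ketone to C9–Me/C16 ketone), the chain is joined at C8, the diol is set, and the eleven-membered ring closes last.
4. Enabling feature: the cyclopentane has its one quaternary carbon (C14) beside the ring-fusion CH (C10), and C11 carries an exocyclic carbonyl-level carbon (C1). A cyclopropane C10–C11–C14 with vinyl and acyl on C11 is therefore a donor–acceptor vinylcyclopropane. Its C11–C14 bond can ionise to a tertiary cation and a dienolate that recloses at C13.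
5. Stereochemistry: CBS reduction sets C9–O (erased later). The lactone tether relays it to C10, C14 and C11 (cis-fused, C1 syn to C9). C5 comes from citronellene. C15 is set by equilibration to the equatorial ketol, C16 by hydroxyl-directed hydride delivery (trans-diol), and C2 in the ring-closing addition.

Key step: step 5

Remark: (S)-β-citronellene (17) is taken as a commercial terpene; lactol 9 (anomers) and carbinol 14 (C9 epimers) are mixtures at a centre that is erased later, and one isomer of each is drawn.

**Route**

Step 1
Reactants: 1 3-methylcyclohex-2-en-1-one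
Product: 2 (S)-3-methylcyclohex-2-en-1-ol
Conditions: (R)-2-methyl-CBS-oxazaborolidine (10 mol %), catecholborane, toluene, −78 °C; NaOH work-up
Reagents that add atoms: none
Why: CBS reduction, in which the enone double bond plays the large group so that the (R)-catalyst should deliver hydride to give the (S)-carbinol at C9, the temporary stereocentre from which the core centres are relayed.

Step 2
Reactants: 2 (S)-3-methylcyclohex-2-en-1-ol; 3 but-3-enoic acid
Product: 4 (S)-3-methylcyclohex-2-en-1-yl but-3-enoate
Conditions: DCC, DMAP (5 mol %), CH2Cl2, 0 °C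
Reagents that add atoms: none
Why: Steglich esterification; low temperature and little DMAP keep the β,γ-unsaturated acyl group out of conjugation, and C9 is not touched.

Step 3
Reactants: 4 (S)-3-methylcyclohex-2-en-1-yl but-3-enoate
Product: 5 (S)-3-methylcyclohex-2-en-1-yl 2-diazobut-3-enoate
Conditions: 4-acetamidobenzenesulfonyl azide, DBU, MeCN, 0 °C; used at once
Reagents that add atoms: 4-acetamidobenzenesulfonyl azide, CC(=O)Nc1ccc(cc1)S(=O)(=O)N=[N+]=[N-]
Why: Regitz diazo transfer to the CH2 that is both allylic and α to the ester gives the vinyldiazoacetate, which is kept cold because it slowly closes to a pyrazole.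

Step 4
Reactants: 5 (S)-3-methylcyclohex-2-en-1-yl 2-diazobut-3-enoate
Product: 6 vinylcyclopropane lactone
Conditions: Rh2(OAc)4 (1 mol %), CH2Cl2, slow addition of 5, 23 °C
Reagents that add atoms: none
Why: intramolecular cyclopropanation by the rhodium vinylcarbenoid; the ester tether lets the carbenoid reach the C10=C14 bond only on the face syn to C9–O, which sets C10, C14 and C11 (lactone carbonyl endo, vinyl exo).

Step 5
Reactants: 6 vinylcyclopropane lactone
Product: 7 cyclopentene lactone
Conditions: Et2AlCl (1.1 equiv), CH2Cl2, −78 → 0 °C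
Reagents that add atoms: none
Why: Proposed new method: Et2AlCl bound to the lactone carbonyl should ionise the C11–C14 bond of the donor–acceptor cyclopropane to a tertiary carbocation at C14 and an aluminium dienolate (O–C1–C11–C12–C13), which recloses through its γ-carbon C13, so that the three-membered ring C10–C11–C14 takes up C12 and C13 and becomes the five-membered ring. The closest known reaction type is the Et2AlCl-promoted vinylcyclopropane-to-cyclopentene rearrangement of 2-alkoxy-1-vinylcyclopropane-1-carboxylates (the second stage of the formal (3+2) annulation of vinylcarbenoids with vinyl ethers); here three alkyl groups stabilise the cation in place of oxygen, which is why the step is argued from mechanism. The cyclopentene closes by C13–C14 bond formation, a 5-endo-trig capture of the cation by the dienolate terminus (the attacking C12=C13 bond lies inside the new ring), formally a 1,3-shift of C14 from C11 to C13. The one stereocentre re-formed is the quaternary C14: C12=C13 stays bound through C11 to C10 on the face of ring B that carried the cyclopropane, so C13 can reach C14 only on that face, the new ring is cis-fused and C14 keeps its configuration, while C9 and C10 are untouched and C11 is sp2 until step 6. The step needs cleavage of C11–C14 and not C11–C10, secured by the tertiary versus secondary cation, and C-closure at C13 in preference to O-closure or proton loss, favoured because O-closure gives a strained ketene acetal that can reopen under the Lewis acid whereas the conjugated alkylidene lactone is the thermodynamic sink.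

Step 6
Reactants: 7 cyclopentene lactone
Product: 8 saturated tricyclic lactone
Conditions: H2 (1 atm), Pd/C (palladium on carbon, 10 %), EtOAc, 23 °C
Reagents that add atoms: none
Why: catalytic hydrogenation of the conjugated trisubstituted alkene from the open face that carries C10–H, which is also the only way to a cis-fused γ-lactone, so C11–H becomes cis to C10–H and C1 stays syn to C9.

Step 7
Reactants: 8 saturated tricyclic lactone
Product: 10 alkynol (C9–OH; C11–C≡CH), via lactol 9 (not isolated)
Conditions: iBu2AlH, CH2Cl2, −78 °C; then MeOH, K2CO3, dimethyl (1-diazo-2-oxopropyl)phosphonate, −78 → 23 °C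
Reagents that add atoms: dimethyl (1-diazo-2-oxopropyl)phosphonate, COP(=O)(OC)C(=[N+]=[N-])C(C)=O
Why: half-reduction of the lactone and Seyferth–Gilbert homologation with the Bestmann–Ohira reagent in one flask turn C1 into the internal alkyne carbon and free C9–OH, the cis-fused lactol holding C11 until the open aldehyde reacts.

Step 8
Reactants: 10 alkynol
Product: 11 alkynyl ketone (C9=O)
Conditions: Dess–Martin periodinane, NaHCO3, CH2Cl2, 23 °C
Reagents that add atoms: none
Why: Dess–Martin oxidation of the secondary alcohol; the cis ring fusion next to the new ketone is the stable one for an angular-methyl hydrindanone.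

Step 9
Reactants: 11 alkynyl ketone
Product: 13 enone (C9=O; C8=C16; silylated alkyne), via bis-silyl enol ether 12 (not isolated)
Conditions: LiN(iPr)2 (2.2 equiv), THF, −78 °C, then Me3SiCl (2.5 equiv); then Pd(OAc)2 (10 mol %), O2 (1 atm), DMSO, 23 °C
Reagents that add atoms: chlorotrimethylsilane, C[Si](C)(C)Cl
Why: kinetic deprotonation at C8 (C10–H is tertiary and shielded) with silylation of both enolate and acetylide, then Saegusa–Ito oxidation in its aerobic catalytic form, gives the C8=C16 enone and leaves the alkyne protected as its silane.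

Step 10
Reactants: 13 enone
Product: 14 tertiary allylic alcohol (C9–OH, C9–Me)
Conditions: MeLi, Et2O/THF, −78 °C
Reagents that add atoms: methyllithium, [Li]C
Why: 1,2-addition of the organolithium to the enone carbonyl brings in the C9 methyl; the configuration of the tertiary carbinol (drawn for attack anti to the C10–C11 bond) is lost in step 11.

Step 11
Reactants: 14 tertiary allylic alcohol
Product: 15 transposed enone (C16=O, C8=C9–Me)
Conditions: pyridinium chlorochromate (C5H5NH)[CrO3Cl], 4 Å molecular sieves, CH2Cl2, 23 °C
Reagents that add atoms: pyridinium chlorochromate, [O-][Cr](=O)(=O)Cl.c1cc[nH+]cc1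
Why: Babler–Dauben oxidative transposition, in which the chromate ester of the tertiary allylic alcohol undergoes a [3,3] shift that places oxygen on C16 and the double bond at C8=C9 before oxidation to the enone.

Step 12
Reactants: 15 transposed enone
Product: 16 α-iodoenone (C8–I)
Conditions: I2, pyridine, CH2Cl2, 23 °C
Reagents that add atoms: iodine, II
Why: α-iodination of the enone by the pyridine addition–iodination–elimination sequence puts the coupling handle on C8.

Step 13
Reactants: 17 (S)-3,7-dimethylocta-1,6-diene
Product: 19 (S)-4-methylhex-5-en-1-ol, via aldehyde 18 (not isolated)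
Conditions: O3 (1 equiv, Sudan red end point), CH2Cl2/MeOH, −78 °C; then NaBH4, −78 → 23 °C
Reagents that add atoms: ozone, [O-][O+]=O
Why: ozonolysis with reductive work-up; ozone takes the electron-rich trisubstituted alkene before the monosubstituted one, and the C5 stereocentre is carried over unchanged from the terpene.

Step 14
Reactants: 19 (S)-4-methylhex-5-en-1-ol
Product: 20 (S)-4-methylhex-5-en-1-yl benzoate
Conditions: BzCl, pyridine, CH2Cl2, 0 °C
Reagents that add atoms: benzoyl chloride, O=C(Cl)c1ccccc1
Why: acylation of the primary alcohol gives an ester without α-hydrogen that survives the later enolate step.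

Step 15
Reactants: 16 α-iodoenone; 20 (S)-4-methylhex-5-en-1-yl benzoate
Product: 22 coupled enone (C7–C8 bond formed), via B-alkyl-9-BBN 21 (not isolated)
Conditions: 20, 9-BBN dimer, THF, 0 → 23 °C; then 16, Pd(dppf)Cl2 (5 mol %), AsPh3, K3PO4 (3 M in H2O), DMF, 23 °C
Reagents that add atoms: none
Why: anti-Markovnikov hydroboration and B-alkyl Suzuki–Miyaura coupling with the α-iodoenone form the C7–C8 bond and complete the tetrasubstituted C8=C9 alkene.

Step 16
Reactants: 22 coupled enone
Product: 24 α'-hydroxy enone (C15–OH cis to C14–Me), via 15-epi-ketol 23 (not isolated)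
Conditions: KN(SiMe3)2, THF, −78 °C; 3-phenyl-2-(phenylsulfonyl)oxaziridine; AcOH; then DBU (0.1 equiv), toluene, 23 °C
Reagents that add atoms: 3-phenyl-2-(phenylsulfonyl)oxaziridine, O=S(=O)(c1ccccc1)N1OC1c1ccccc1
Why: Davis hydroxylation of the kinetic cross-conjugated enolate at C15 followed by base equilibration of the epimerisable ketol, which should settle on the equatorial C15–OH cis to the C14 methyl, because allylic strain with the C9 methyl makes the C10–C11 bond pseudoaxial and the axial epimer 23 would be syn-axial to it.

Step 17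
Reactants: 24 α'-hydroxy enone
Product: 25 trans-diol
Conditions: Me4NBH(OAc)3, MeCN/AcOH (1:1), −30 °C
Reagents that add atoms: none
Why: hydroxyl-directed reduction of the Evans–Saksena type, the hydride being passed from boron bound to the C15 oxygen to the same face of the C16 carbonyl, so that the new C16–OH is trans to C15–OH.

Step 18
Reactants: 25 trans-diol
Product: 26 bis(triethylsilyl) ether
Conditions: Et3SiOTf, 2,6-lutidine, CH2Cl2, −78 → 0 °C
Reagents that add atoms: triethylsilyl trifluoromethanesulfonate, CC[Si](CC)(CC)OS(=O)(=O)C(F)(F)F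
Why: silylation with the silyl triflate covers the hindered trans-diol so that only C2–OH can be acetylated later.

Step 19
Reactants: 26 bis(triethylsilyl) ether
Product: 27 primary alcohol with terminal alkyne
Conditions: K2CO3, MeOH, 23 °C
Reagents that add atoms: none
Why: base-catalysed methanolysis removes the benzoate and the alkynylsilane in one operation while the secondary silyl ethers stay.

Step 20
Reactants: 27 primary alcohol with terminal alkyne
Product: 29 2-iodoalkene alcohol, via alkenylalane 28 (not isolated)
Conditions: Ni(dppp)Cl2 (3 mol %), iBu2AlH (2.5 equiv), THF, 0 → 23 °C; then I2, THF, 0 °C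
Reagents that add atoms: iodine, II
Why: nickel-catalysed Markovnikov hydroalumination of the terminal alkyne (the first equivalent of hydride is spent on the hydroxyl) and iodinolysis of the C–Al bond give the 2-iodo-1-alkene at C1.

Step 21
Reactants: 29 2-iodoalkene alcohol
Product: 30 iodo aldehyde
Conditions: Dess–Martin periodinane, NaHCO3, CH2Cl2, 0 → 23 °C
Reagents that add atoms: none
Why: Dess–Martin oxidation of the primary alcohol to the C2 aldehyde without touching the alkenyl iodide or the silyl ethers.

Step 22
Reactants: 30 iodo aldehyde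
Product: 31 macrocyclic allylic alcohol
Conditions: CrCl2 (8 equiv), NiCl2 (2 mol %), DMSO/THF (3:1), 2 mM, 23 °C
Reagents that add atoms: none
Why: Nozaki–Hiyama–Kishi macrocyclisation, the alkenylchromium from the iodide adding to the aldehyde to close the eleven-membered ring at C1–C2; the aldehyde is expected to be attacked on its outward face with C2–O turned away from ring B, giving the (S)-carbinol.

Step 23
Reactants: 31 macrocyclic allylic alcohol
Product: 32 macrocyclic acetate
Conditions: Ac2O, pyridine, DMAP (cat.), CH2Cl2, 23 °C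
Reagents that add atoms: acetic anhydride, CC(=O)OC(C)=O
Why: acetylation of the only free hydroxyl.

Step 24
Reactants: 32 macrocyclic acetate
Product: 33 CNP0192310.1
Conditions: HF·pyridine, pyridine, THF, 0 → 23 °C
Reagents that add atoms: none
Why: buffered fluoride desilylation frees the C15/C16 diol and leaves the allylic acetate in place.

**Compound list**

1 | 3-methylcyclohex-2-en-1-one | CC1=CC(=O)CCC1 | starting material
2 | (S)-3-methylcyclohex-2-en-1-ol | O[C@@H]1C=C(C)CCC1 | intermediate
3 | but-3-enoic acid | C=CCC(=O)O | starting material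
4 | (S)-3-methylcyclohex-2-en-1-yl but-3-enoate | C=CCC(=O)O[C@@H]1C=C(C)CCC1 | intermediate
5 | (S)-3-methylcyclohex-2-en-1-yl 2-diazobut-3-enoate | C=CC(=[N+]=[N-])C(=O)O[C@@H]1C=C(C)CCC1 | intermediate
6 | vinylcyclopropane lactone (cyclopropane C10–C11–C14 on ring B; C11 carries vinyl, exo, and the lactone C1(=O)–O–C9, endo; C14 carries Me) | O=C1O[C@H]2CCC[C@]3(C)[C@H]2[C@]13C=C | intermediate
7 | cyclopentene lactone (ring B cis-fused to the cyclopentene; C11=C12 conjugated to the lactone C1(=O)–O–C9) | O=C1O[C@H]2CCC[C@@]3(C)CC=C1[C@@H]23 | intermediate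
8 | saturated tricyclic lactone (C9–O, C10–C11 and C14–C13 on one face of ring B; C11–H cis to C10–H) | O=C1O[C@H]2CCC[C@@]3(C)CC[C@@H]1[C@@H]23 | intermediate
9 | lactol of 8 (exo-hydroxy anomer drawn) | O[C@@H]1O[C@H]2CCC[C@@]3(C)CC[C@@H]1[C@@H]23 | intermediate
10 | alkynol (cis-hydrindane; C9–OH; C11–C≡CH) | O[C@H]1CCC[C@@]2(C)CC[C@@H](C#C)[C@@H]12 | intermediate
11 | alkynyl ketone (C9=O) | O=C1CCC[C@@]2(C)CC[C@@H](C#C)[C@@H]12 | intermediate
12 | bis-silyl enol ether (C9–OSiMe3, C8=C9; alkyne C-silylated) | C[Si](C)(C)OC1=CCC[C@@]2(C)CC[C@@H](C#C[Si](C)(C)C)[C@@H]12 | intermediate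
13 | enone (C9=O, C8=C16; trimethylsilylalkyne) | O=C1C=CC[C@@]2(C)CC[C@@H](C#C[Si](C)(C)C)[C@@H]12 | intermediate
14 | tertiary allylic alcohol (C9–OH, C9–Me; C8=C16) | C[C@]1(O)C=CC[C@@]2(C)CC[C@@H](C#C[Si](C)(C)C)[C@@H]12 | intermediate
15 | transposed enone (C16=O, C8=C9–Me) | CC1=CC(=O)C[C@@]2(C)CC[C@@H](C#C[Si](C)(C)C)[C@@H]12 | intermediate
16 | α-iodoenone (C8–I) | CC1=C(I)C(=O)C[C@@]2(C)CC[C@@H](C#C[Si](C)(C)C)[C@@H]12 | intermediate
17 | (S)-3,7-dimethylocta-1,6-diene, (S)-β-citronellene | C=C[C@@H](C)CCC=C(C)C | starting material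
18 | (S)-4-methylhex-5-enal | C=C[C@@H](C)CCC=O | intermediate
19 | (S)-4-methylhex-5-en-1-ol | C=C[C@@H](C)CCCO | intermediate
20 | (S)-4-methylhex-5-en-1-yl benzoate | C=C[C@@H](C)CCCOC(=O)c1ccccc1 | intermediate
21 | 9-[(3R)-6-(benzoyloxy)-3-methylhexyl]-9-borabicyclo[3.3.1]nonane | O=C(OCCC[C@H](C)CCB1C2CCCC1CCC2)c1ccccc1 | intermediate
22 | coupled enone (C8 carries the C7–C2 chain, C2–OBz) | CC1=C(CC[C@@H](C)CCCOC(=O)c2ccccc2)C(=O)C[C@@]3(C)CC[C@@H](C#C[Si](C)(C)C)[C@@H]13 | intermediate
23 | 15-epi-ketol (C15–OH trans to C14–Me) | CC1=C(CC[C@@H](C)CCCOC(=O)c2ccccc2)C(=O)[C@@H](O)[C@@]3(C)CC[C@@H](C#C[Si](C)(C)C)[C@@H]13 | intermediate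
24 | α'-hydroxy enone (C15–OH cis to C14–Me) | CC1=C(CC[C@@H](C)CCCOC(=O)c2ccccc2)C(=O)[C@H](O)[C@@]3(C)CC[C@@H](C#C[Si](C)(C)C)[C@@H]13 | intermediate
25 | trans-diol (C15–OH cis to C14–Me, C16–OH on the cyclopentane face) | CC1=C(CC[C@@H](C)CCCOC(=O)c2ccccc2)[C@@H](O)[C@H](O)[C@@]3(C)CC[C@@H](C#C[Si](C)(C)C)[C@@H]13 | intermediate
26 | bis(triethylsilyl) ether of 25 | CC1=C(CC[C@@H](C)CCCOC(=O)c2ccccc2)[C@@H](O[Si](CC)(CC)CC)[C@H](O[Si](CC)(CC)CC)[C@@]3(C)CC[C@@H](C#C[Si](C)(C)C)[C@@H]13 | intermediate
27 | primary alcohol with terminal alkyne | CC1=C(CC[C@@H](C)CCCO)[C@@H](O[Si](CC)(CC)CC)[C@H](O[Si](CC)(CC)CC)[C@@]3(C)CC[C@@H](C#C)[C@@H]13 | intermediate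
28 | alkenylalane (C1–Al(iBu)2; C2–O–Al(iBu)2) | CC1=C(CC[C@@H](C)CCCO[Al](CC(C)C)CC(C)C)[C@@H](O[Si](CC)(CC)CC)[C@H](O[Si](CC)(CC)CC)[C@@]3(C)CC[C@@H](C(=C)[Al](CC(C)C)CC(C)C)[C@@H]13 | intermediate
29 | 2-iodoalkene alcohol (C1(I)=CH2; C2–OH primary) | CC1=C(CC[C@@H](C)CCCO)[C@@H](O[Si](CC)(CC)CC)[C@H](O[Si](CC)(CC)CC)[C@@]3(C)CC[C@@H](C(I)=C)[C@@H]13 | intermediate
30 | iodo aldehyde (C2=O) | CC1=C(CC[C@@H](C)CCC=O)[C@@H](O[Si](CC)(CC)CC)[C@H](O[Si](CC)(CC)CC)[C@@]3(C)CC[C@@H](C(I)=C)[C@@H]13 | intermediate
31 | macrocyclic allylic alcohol ((2S)-OH; C15, C16 as triethylsilyl ethers) | C=C1[C@@H](O)CC[C@H](C)CCC2=C(C)[C@@H]3[C@H]1CC[C@]3(C)[C@@H](O[Si](CC)(CC)CC)[C@@H]2O[Si](CC)(CC)CC | intermediate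
32 | macrocyclic acetate (C2–OAc; C15, C16 as triethylsilyl ethers) | C=C1[C@@H](OC(C)=O)CC[C@H](C)CCC2=C(C)[C@@H]3[C@H]1CC[C@]3(C)[C@@H](O[Si](CC)(CC)CC)[C@@H]2O[Si](CC)(CC)CC | intermediate
33 | CNP0192310.1 (2S,5R,10S,11R,14S,15R,16R in the locants above) | C=C1[C@@H](OC(C)=O)CC[C@H](C)CCC2=C(C)[C@@H]3[C@H]1CC[C@]3(C)[C@@H](O)[C@@H]2O | target

**Step count and risks**

Total step count: 24. Longest linear sequence: 22 steps (steps 1–12 and 15–24, from 1); steps 13 and 14 make the side chain.

Steps most likely to fail:

1. Step 5 (bears the label "Proposed new method:"). After ionisation, the C14 cation may lose a proton or take a hydride from C10 faster than C13 captures it, which would give ring-opened dienes and no cyclopentene. Heating is no remedy: the vinyl group is cis to the C14 methyl, so a homo-1,5-hydrogen shift would open the cyclopropane first.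
   Fallback (known chemistry): sets out from 1 and comes back at 11. Copper-catalysed asymmetric conjugate addition of [4-(trimethylsilyl)but-3-yn-1-yl]magnesium bromide to 1 (Cu(OTf)2, chiral N-heterocyclic carbene ligand chosen for the C14 configuration shown, Et2O, −30 °C), with trapping of the enolate by iPr3SiOTf, would give silyl enol ether F1. K2CO3 in MeOH would free the alkyne to give enol ether F2. Ph3PAuCl/AgBF4 in CH2Cl2/MeOH would close the cyclopentane by 5-exo-dig attack of C10 on the gold-bound alkyne and give the cis-fused methylene ketone F3. Hydroboration with 9-BBN from the convex face and NaBO3 oxidation would give hydroxy ketone F4 (C1 syn to C9). Dess–Martin oxidation would give keto aldehyde F5, and Seyferth–Gilbert homologation with the Bestmann–Ohira reagent would then give 11.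

2. Step 16. The oxaziridine may attack the enolate mainly on the face that leads to the axial 15-epimer, and the base equilibration may be slow or accompanied by enediol formation and air oxidation, so that the wrong C15 configuration is carried into the diol.

3. Step 22. Facial selectivity at the aldehyde carbon in the ring-closing addition may be poor, since macrocyclic control of C2 is hard to predict.
   Fallback: sets out from 30 and comes back at 31. Whatever mixture of 31 and its C2-epimeric alcohol F6 the Nozaki–Hiyama–Kishi closure gives would be oxidised (Dess–Martin periodinane) to α-methylene ketone F7. F7 would then be reduced under reagent control with (R)-2-methyl-CBS-oxazaborolidine and catecholborane to the (S)-alcohol 31.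

Further compounds

F1 | step 5 | triisopropylsilyl enol ether of (S)-3-methyl-3-[4-(trimethylsilyl)but-3-yn-1-yl]cyclohexanone (C9–O–Si, C9=C10) | CC(C)[Si](C(C)C)(C(C)C)OC1=C[C@](C)(CCC#C[Si](C)(C)C)CCC1
F2 | step 5 | triisopropylsilyl enol ether with free terminal alkyne | CC(C)[Si](C(C)C)(C(C)C)OC1=C[C@](C)(CCC#C)CCC1
F3 | step 5 | cis-fused methylene ketone (C9=O; C11=CH2) | O=C1CCC[C@@]2(C)CCC(=C)[C@@H]12
F4 | step 5 | hydroxy ketone (C9=O; C11–CH2OH syn to C9) | O=C1CCC[C@@]2(C)CC[C@@H](CO)[C@@H]12
F5 | step 5 | keto aldehyde (C9=O; C11–CHO) | O=C1CCC[C@@]2(C)CC[C@@H](C=O)[C@@H]12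
F6 | step 22 | C2-epimeric macrocyclic allylic alcohol ((2R)-OH) | C=C1[C@H](O)CC[C@H](C)CCC2=C(C)[C@@H]3[C@H]1CC[C@]3(C)[C@@H](O[Si](CC)(CC)CC)[C@@H]2O[Si](CC)(CC)CC
F7 | step 22 | macrocyclic α-methylene ketone (C2=O) | C=C1C(=O)CC[C@H](C)CCC2=C(C)[C@@H]3[C@H]1CC[C@]3(C)[C@@H](O[Si](CC)(CC)CC)[C@@H]2O[Si](CC)(CC)CC
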